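**Plan**
- Retrosynthetic cuts: first the two ring B bonds C6–CH2 and C1–C(=O) together (insertion of an aryne into the malonyl C–C bond of a ring A aryl malonamate). Then the ring B CH2C(=O)–pentyl bond (amide to ketone), the ring A O–C(=O)CH2 ester bond, and the ring A CH2–C(=O) bond (toluate acylation).
- Enabling feature: ring B carries two neighbouring carbon substituents, the depside carbonyl on C1 and the side-chain CH2 on C6, with oxygen on C2 (beside C1) and C4. This is the pattern delivered by the two reactive carbons of 3,5-bis(benzyloxy)benzyne when a carbanion adds remote from the C3 oxygen and an acyl group shifts to the carbon next to it.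
- Forward order: orsellinic acid gives the ring A phenol 12 (benzyl ester, 2-O-benzyl, side-chain ketone as dioxolane), which is esterified to malonamate 15; phenol 16 gives silyl triflate 20. Then 15 + 20 give 23, in which the depside ester already joins both rings; pentyl ketone formation, ketal hydrolysis and hydrogenolysis give 27.
- No ring is formed (both benzene rings are purchased) and the target is achiral, so no stereocentre has to be set.

Key step: step 12

Remark on the chemistry: the ring B ketone is carried through the key step as an N-methoxy-N-methylamide and the ring A ketone as a dioxolane; LiN(i-Pr)2, n-BuLi and pentylmagnesium bromide are used as purchased solutions, and all equivalents and temperatures are proposals.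

**Route**

Step 1
Reactants: 1 hexanoyl chloride; 2 N,O-dimethylhydroxylamine hydrochloride
Product: 3 N-methoxy-N-methylhexanamide
Conditions: K2CO3, CH2Cl2/H2O, 0 °C → rt
Reagents that add atoms: none
Why: Schotten–Baumann N-acylation of the hydroxylamine by the acid chloride should give the amide cleanly, the carbonate taking up both equivalents of HCl.

Step 2
Reactants: 4 2,4-dihydroxy-6-methylbenzoic acid (orsellinic acid)
Product: 5 benzyl 2,4-dihydroxy-6-methylbenzoate
Conditions: BnBr, KHCO3, DMF, rt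
Reagents that add atoms: benzyl bromide, BrCc1ccccc1
Why: Carboxylate O-alkylation (SN2); hydrogen carbonate deprotonates only the carboxylic acid, so the phenols stay free, and room temperature avoids decarboxylation of the acid.

Step 3
Reactants: 5 benzyl 2,4-dihydroxy-6-methylbenzoate
Product: 6 benzyl 2-hydroxy-6-methyl-4-(prop-2-en-1-yloxy)benzoate
Conditions: allyl bromide (1.05 equiv), K2CO3, acetone, reflux
Reagents that add atoms: allyl bromide, C=CCBr
Why: Williamson etherification should occur only at the more acidic, unencumbered 4-OH, because the 2-OH is held in a hydrogen bond to the ester carbonyl.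

Step 4
Reactants: 6 benzyl 2-hydroxy-6-methyl-4-(prop-2-en-1-yloxy)benzoate
Product: 7 benzyl 2-(benzyloxy)-6-methyl-4-(prop-2-en-1-yloxy)benzoate
Conditions: BnBr, K2CO3, DMF, 60 °C
Reagents that add atoms: benzyl bromide, BrCc1ccccc1
Why: Williamson etherification of the remaining hydrogen-bonded phenol under more forcing conditions, well below the temperature of a Claisen rearrangement of the allyl ether.

Step 5
Reactants: 7 benzyl 2-(benzyloxy)-6-methyl-4-(prop-2-en-1-yloxy)benzoate; 3 N-methoxy-N-methylhexanamide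
Product: 10 benzyl 2-(benzyloxy)-6-(2-oxoheptyl)-4-(prop-2-en-1-yloxy)benzoate, via lithiated toluate 8 (not isolated), via lithium hemiaminal alkoxide 9 (not isolated)
Conditions: LiN(i-Pr)2 (2 equiv), THF, −78 °C; 3, −78 °C; AcOH, −78 °C → rt
Reagents that add atoms: none
Why: Lateral lithiation of the ortho-toluate gives the ester-stabilized benzylic anion 8, which is acylated by the amide (toluate anion acylation); the chelated tetrahedral adduct 9 prevents over-addition and releases the ketone only on the cold acidic quench.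

Step 6
Reactants: 10 benzyl 2-(benzyloxy)-6-(2-oxoheptyl)-4-(prop-2-en-1-yloxy)benzoate
Product: 11 benzyl 2-(benzyloxy)-6-[(2-pentyl-1,3-dioxolan-2-yl)methyl]-4-(prop-2-en-1-yloxy)benzoate
Conditions: TMSOCH2CH2OTMS, TMSOTf (5 mol %), CH2Cl2, −78 → −20 °C; then pyridine
Reagents that add atoms: 1,2-bis(trimethylsilyloxy)ethane, C[Si](C)(C)OCCO[Si](C)(C)C
Why: Noyori ketalization, driven by formation of hexamethyldisiloxane, works at low temperature and so avoids the hot protic acid that could lactonize the keto ester to an isocoumarin.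

Step 7
Reactants: 11 benzyl 2-(benzyloxy)-6-[(2-pentyl-1,3-dioxolan-2-yl)methyl]-4-(prop-2-en-1-yloxy)benzoate
Product: 12 benzyl 2-(benzyloxy)-4-hydroxy-6-[(2-pentyl-1,3-dioxolan-2-yl)methyl]benzoate
Conditions: Pd(PPh3)4 (2 mol %), morpholine, THF, rt
Reagents that add atoms: none
Why: Tsuji–Trost deallylation: zerovalent palladium ionizes the aryl allyl ether to a π-allyl complex that morpholine captures, leaving benzyl ether, benzyl ester and dioxolane untouched.

Step 8
Reactants: 13 2,2-dimethyl-1,3-dioxane-4,6-dione (Meldrum's acid); 2 N,O-dimethylhydroxylamine hydrochloride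
Product: 14 3-[methoxy(methyl)amino]-3-oxopropanoic acid
Conditions: Et3N (1.0 equiv), MeCN, sealed vessel, 60 °C
Reagents that add atoms: none
Why: Ring-opening aminolysis of Meldrum's acid by the weakly basic hydroxylamine (freed by exactly one equivalent of Et3N, so the dione is not parked as its unreactive anion) gives the malonic half-amide with loss of acetone and stops there because the product acid is no longer an acyl donor.

Step 9
Reactants: 12 benzyl 2-(benzyloxy)-4-hydroxy-6-[(2-pentyl-1,3-dioxolan-2-yl)methyl]benzoate; 14 3-[methoxy(methyl)amino]-3-oxopropanoic acid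
Product: 15 benzyl 2-(benzyloxy)-4-({3-[methoxy(methyl)amino]-3-oxopropanoyl}oxy)-6-[(2-pentyl-1,3-dioxolan-2-yl)methyl]benzoate
Conditions: DCC, DMAP (5 mol %), CH2Cl2, 0 °C → rt
Reagents that add atoms: none
Why: Steglich esterification of the only free hydroxyl with an unhindered malonic half-acid, a donor that carbodiimides activate readily (through its acylketene), so the later depside oxygen–carbonyl bond is made without any crowded benzoyl donor.

Step 10
Reactants: 16 3,5-bis(benzyloxy)phenol
Product: 17 3,5-bis(benzyloxy)-2-bromophenol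
Conditions: NBS (1.0 equiv), CH2Cl2, −78 → −20 °C
Reagents that add atoms: N-bromosuccinimide, O=C1CCC(=O)N1Br
Why: Electrophilic aromatic bromination; hydrogen-bonded delivery from the phenol in a non-coordinating solvent and the crowding of C4 between two benzyloxy groups should favour C2, while one equivalent at low temperature limits polybromination.

Step 11
Reactants: 17 3,5-bis(benzyloxy)-2-bromophenol
Product: 20 3,5-bis(benzyloxy)-2-(trimethylsilyl)phenyl trifluoromethanesulfonate, via aryl trimethylsilyl ether 18 (not isolated), via lithium 2-silylphenoxide 19 (not isolated)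
Conditions: HMDS, THF, 70 °C, then evaporation; n-BuLi, THF, −100 °C; Tf2O, −100 → −78 °C
Reagents that add atoms: hexamethyldisilazane, C[Si](C)(C)N[Si](C)(C)C; trifluoromethanesulfonic anhydride, O=S(=O)(OS(=O)(=O)C(F)(F)F)C(F)(F)F
Why: O-silylation, bromine–lithium exchange on 18 and a 1,3 O→C silyl shift (retro-Brook rearrangement) give phenoxide 19, which Tf2O traps; this one-flask sequence is the standard entry to ortho-silylaryl triflates, and the exchange at −100 °C outruns any metalation of the benzyl ethers.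

Step 12
Reactants: 15 benzyl 2-(benzyloxy)-4-({3-[methoxy(methyl)amino]-3-oxopropanoyl}oxy)-6-[(2-pentyl-1,3-dioxolan-2-yl)methyl]benzoate; 20 3,5-bis(benzyloxy)-2-(trimethylsilyl)phenyl trifluoromethanesulfonate
Product: 23 benzyl 2-(benzyloxy)-4-[(2,4-bis(benzyloxy)-6-{2-[methoxy(methyl)amino]-2-oxoethyl}benzoyl)oxy]-6-[(2-pentyl-1,3-dioxolan-2-yl)methyl]benzoate, via 3,5-bis(benzyloxy)benzyne 21 (not isolated), via cesium benzocyclobutenoxide 22 (not isolated)
Conditions: CsF (3 equiv), MeCN, 25 °C then 40 °C; 20 (1.5 equiv) added in portions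
Reagents that add atoms: none
Why: Proposed new method: fluoride removes the silyl group of 20 and triflate departs to give aryne 21, the fluoride-generated carbanion of 15 attacks the aryne carbon remote from the C3 benzyloxy group, the aryl anion thus placed beside that oxygen adds to the aryl ester carbonyl to give the four-membered alkoxide 22, and C–C fragmentation of 22 to the amide-stabilized benzylic anion followed by proton transfer from a further molecule of 15 should deliver 23 with the ester carbon moved from the malonyl carbon onto ring B. The closest known reaction type is the fluoride-mediated insertion of arynes, including 3-alkoxy- and 3,5-dialkoxybenzynes, into the C–C σ bond of malonates and β-ketoesters (aryne acyl-alkylation), whereas a mixed aryl ester and N-methoxy-N-methylamide partner is untested. No ring of the target is closed, the only ring formed being the transient cyclobutene ring of 22 by 4-exo-trig closure, and no stereocentre is created because those of 22 vanish on fragmentation. The regioselectivity needed is attack meta to the C3 oxygen, secured by the inductive stabilization of an aryl anion ortho to the benzyloxy group and by the matching distortion of the aryne. The chemoselectivity needed is capture of the aryl anion by the aryl ester rather than by the amide carbonyl or by a proton, secured because the aryl ester is the most electrophilic carbonyl within reach, the amide the least, and the ring A benzyl ester remote. The main competing process, loss of the ring A phenoxide from the enolate of 15 as a ketene, is held back by the weak fluoride base, the mild temperature and the excess of 20, and if 22 instead expels the phenoxide, its re-addition to the strained benzocyclobutenone and ring opening should lead to the same 23.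

Step 13
Reactants: 23 benzyl 2-(benzyloxy)-4-[(2,4-bis(benzyloxy)-6-{2-[methoxy(methyl)amino]-2-oxoethyl}benzoyl)oxy]-6-[(2-pentyl-1,3-dioxolan-2-yl)methyl]benzoate
Product: 25 benzyl 2-(benzyloxy)-4-{[2,4-bis(benzyloxy)-6-(2-oxoheptyl)benzoyl]oxy}-6-[(2-pentyl-1,3-dioxolan-2-yl)methyl]benzoate, via dichlorocerium hemiaminal chelate 24 (not isolated)
Conditions: CeCl3 (anhydrous), n-C5H11MgBr, THF, −78 °C; AcOH/THF, −78 °C
Reagents that add atoms: pentylmagnesium bromide, CCCCC[Mg]Br
Why: Weinreb ketone synthesis with an organocerium reagent, whose low basicity spares the acidic benzylic CH2, whose chelated adduct 24 holds until the cold quench, and which should not reach the two 2,6-disubstituted benzoate esters.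

Step 14
Reactants: 25 benzyl 2-(benzyloxy)-4-{[2,4-bis(benzyloxy)-6-(2-oxoheptyl)benzoyl]oxy}-6-[(2-pentyl-1,3-dioxolan-2-yl)methyl]benzoate
Product: 26 benzyl 2-(benzyloxy)-4-{[2,4-bis(benzyloxy)-6-(2-oxoheptyl)benzoyl]oxy}-6-(2-oxoheptyl)benzoate
Conditions: 1 M aq. HCl, THF, rt
Reagents that add atoms: water, O
Why: Acid-catalysed ketal hydrolysis of a dialkyl ketone dioxolane is fast in dilute aqueous acid at room temperature, conditions under which the crowded aryl benzoate, the benzyl ester and the benzyl ethers should persist.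

Step 15
Reactants: 26 benzyl 2-(benzyloxy)-4-{[2,4-bis(benzyloxy)-6-(2-oxoheptyl)benzoyl]oxy}-6-(2-oxoheptyl)benzoate
Product: 27 4-{[2,4-dihydroxy-6-(2-oxoheptyl)benzoyl]oxy}-2-hydroxy-6-(2-oxoheptyl)benzoic acid
Conditions: H2 (1 atm), 10% Pd/C, EtOAc, rt
Reagents that add atoms: none
Why: Hydrogenolysis of three aryl benzyl ethers and one benzyl ester over palladium on carbon is neutral, so the depside ester and the two non-conjugated ketones should survive and the target is released in the last, reagent-free operation.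

**Compound list**
1 | hexanoyl chloride | CCCCCC(Cl)=O | starting material
2 | N,O-dimethylhydroxylamine hydrochloride | CNOC.Cl | starting material
3 | N-methoxy-N-methylhexanamide | CCCCCC(=O)N(C)OC | intermediate
4 | 2,4-dihydroxy-6-methylbenzoic acid (orsellinic acid) | Cc1cc(O)cc(O)c1C(=O)O | starting material
5 | benzyl 2,4-dihydroxy-6-methylbenzoate | Cc1cc(O)cc(O)c1C(=O)OCc1ccccc1 | intermediate
6 | benzyl 2-hydroxy-6-methyl-4-(prop-2-en-1-yloxy)benzoate | Cc1cc(OCC=C)cc(O)c1C(=O)OCc1ccccc1 | intermediate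
7 | benzyl 2-(benzyloxy)-6-methyl-4-(prop-2-en-1-yloxy)benzoate | Cc1cc(OCC=C)cc(OCc2ccccc2)c1C(=O)OCc1ccccc1 | intermediate
8 | benzyl 2-(benzyloxy)-6-(lithiomethyl)-4-(prop-2-en-1-yloxy)benzoate (lithiated toluate, not isolated) | [Li]Cc1cc(OCC=C)cc(OCc2ccccc2)c1C(=O)OCc1ccccc1 | intermediate
9 | lithium alkoxide of the tetrahedral adduct of 8 and 3 (racemic, not isolated) | CCCCCC(O[Li])(N(C)OC)Cc1cc(OCC=C)cc(OCc2ccccc2)c1C(=O)OCc1ccccc1 | intermediate
10 | benzyl 2-(benzyloxy)-6-(2-oxoheptyl)-4-(prop-2-en-1-yloxy)benzoate | CCCCCC(=O)Cc1cc(OCC=C)cc(OCc2ccccc2)c1C(=O)OCc1ccccc1 | intermediate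
11 | benzyl 2-(benzyloxy)-6-[(2-pentyl-1,3-dioxolan-2-yl)methyl]-4-(prop-2-en-1-yloxy)benzoate | CCCCCC1(Cc2cc(OCC=C)cc(OCc3ccccc3)c2C(=O)OCc2ccccc2)OCCO1 | intermediate
12 | benzyl 2-(benzyloxy)-4-hydroxy-6-[(2-pentyl-1,3-dioxolan-2-yl)methyl]benzoate | CCCCCC1(Cc2cc(O)cc(OCc3ccccc3)c2C(=O)OCc2ccccc2)OCCO1 | intermediate
13 | 2,2-dimethyl-1,3-dioxane-4,6-dione (Meldrum's acid) | CC1(C)OC(=O)CC(=O)O1 | starting material
14 | 3-[methoxy(methyl)amino]-3-oxopropanoic acid | CON(C)C(=O)CC(=O)O | intermediate
15 | benzyl 2-(benzyloxy)-4-({3-[methoxy(methyl)amino]-3-oxopropanoyl}oxy)-6-[(2-pentyl-1,3-dioxolan-2-yl)methyl]benzoate | CCCCCC1(Cc2cc(OC(=O)CC(=O)N(C)OC)cc(OCc3ccccc3)c2C(=O)OCc2ccccc2)OCCO1 | intermediate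
16 | 3,5-bis(benzyloxy)phenol | Oc1cc(OCc2ccccc2)cc(OCc2ccccc2)c1 | starting material
17 | 3,5-bis(benzyloxy)-2-bromophenol | Oc1cc(OCc2ccccc2)cc(OCc2ccccc2)c1Br | intermediate
18 | [3,5-bis(benzyloxy)-2-bromophenoxy]trimethylsilane (not isolated) | C[Si](C)(C)Oc1cc(OCc2ccccc2)cc(OCc2ccccc2)c1Br | intermediate
19 | lithium 3,5-bis(benzyloxy)-2-(trimethylsilyl)phenoxide (not isolated) | [Li]Oc1cc(OCc2ccccc2)cc(OCc2ccccc2)c1[Si](C)(C)C | intermediate
20 | 3,5-bis(benzyloxy)-2-(trimethylsilyl)phenyl trifluoromethanesulfonate | C[Si](C)(C)c1c(OCc2ccccc2)cc(OCc2ccccc2)cc1OS(=O)(=O)C(F)(F)F | intermediate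
21 | 3,5-bis(benzyloxy)benzyne (1,2-didehydro-3,5-bis(benzyloxy)benzene, not isolated) | C1#CC(OCc2ccccc2)=CC(OCc2ccccc2)=C1 | intermediate
22 | cesium benzocyclobutenoxide from addition of the carbanion of 15 to 21 and 4-exo-trig closure (mixture of stereoisomers, not isolated) | [Cs]OC1(Oc2cc(CC3(CCCCC)OCCO3)c(C(=O)OCc3ccccc3)c(OCc3ccccc3)c2)C(C(=O)N(C)OC)c2cc(OCc3ccccc3)cc(OCc3ccccc3)c21 | intermediate
23 | benzyl 2-(benzyloxy)-4-[(2,4-bis(benzyloxy)-6-{2-[methoxy(methyl)amino]-2-oxoethyl}benzoyl)oxy]-6-[(2-pentyl-1,3-dioxolan-2-yl)methyl]benzoate | CCCCCC1(Cc2cc(OC(=O)c3c(OCc4ccccc4)cc(OCc4ccccc4)cc3CC(=O)N(C)OC)cc(OCc3ccccc3)c2C(=O)OCc2ccccc2)OCCO1 | intermediate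
24 | dichlorocerium alkoxide of the tetrahedral adduct of 23 and the pentyl reagent (racemic, not isolated) | CCCCCC(O[Ce](Cl)Cl)(N(C)OC)Cc1cc(OCc2ccccc2)cc(OCc2ccccc2)c1C(=O)Oc1cc(CC2(CCCCC)OCCO2)c(C(=O)OCc2ccccc2)c(OCc2ccccc2)c1 | intermediate
25 | benzyl 2-(benzyloxy)-4-{[2,4-bis(benzyloxy)-6-(2-oxoheptyl)benzoyl]oxy}-6-[(2-pentyl-1,3-dioxolan-2-yl)methyl]benzoate | CCCCCC(=O)Cc1cc(OCc2ccccc2)cc(OCc2ccccc2)c1C(=O)Oc1cc(CC2(CCCCC)OCCO2)c(C(=O)OCc2ccccc2)c(OCc2ccccc2)c1 | intermediate
26 | benzyl 2-(benzyloxy)-4-{[2,4-bis(benzyloxy)-6-(2-oxoheptyl)benzoyl]oxy}-6-(2-oxoheptyl)benzoate | CCCCCC(=O)Cc1cc(OCc2ccccc2)cc(OCc2ccccc2)c1C(=O)Oc1cc(CC(=O)CCCCC)c(C(=O)OCc2ccccc2)c(OCc2ccccc2)c1 | intermediate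
27 | 4-{[2,4-dihydroxy-6-(2-oxoheptyl)benzoyl]oxy}-2-hydroxy-6-(2-oxoheptyl)benzoic acid (CNP0165432.0) | CCCCCC(=O)Cc1cc(OC(=O)c2c(O)cc(O)cc2CC(=O)CCCCC)cc(O)c1C(=O)O | target

**Step count and risks**

Total: 15 steps. Longest linear sequence: 11 steps (steps 2, 3, 4, 5, 6, 7, 9, 12, 13, 14, 15, from orsellinic acid 4 to 27).

Steps most likely to fail:

1. Step 12 (the proposed new method). The enolate of 15 may expel the ring A phenoxide as a ketene before it meets the aryne, and that phenoxide would then be O-arylated by 21. Alternatively the aryl anion may be protonated before the acyl shift, leaving simple α-arylation. The fallback uses known chemistry and makes the depside ester by classical esterification. It sets out from 12: O-benzylation (BnBr, K2CO3, DMF) should give benzyl 2,4-bis(benzyloxy)-6-[(2-pentyl-1,3-dioxolan-2-yl)methyl]benzoate F1. Saponification of this hindered ester (KOH, DMSO/H2O, 80 °C) should give 2,4-bis(benzyloxy)-6-[(2-pentyl-1,3-dioxolan-2-yl)methyl]benzoic acid F2. Steglich coupling of F2 with a second portion of 12 (DCC, DMAP, CH2Cl2, prolonged) should give the bis-dioxolane depside benzyl 2-(benzyloxy)-4-({2,4-bis(benzyloxy)-6-[(2-pentyl-1,3-dioxolan-2-yl)methyl]benzoyl}oxy)-6-[(2-pentyl-1,3-dioxolan-2-yl)methyl]benzoate F3. Both ketals of F3 should fall under the acid conditions of step 14, so this path comes back to the route at 26.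

2. Step 13. The organometallic may deprotonate the benzylic CH2, after which the amide enolate oxygen can attack the neighbouring depside carbonyl and expel the ring A phenoxide (isocoumarin formation); the tetrahedral adduct may also collapse early and over-add. The fallback forms the ketone by a palladium-catalysed coupling that involves no hard nucleophile. It sets out from 12: DCC esterification with commercial 3-(tert-butoxy)-3-oxopropanoic acid should give benzyl 2-(benzyloxy)-4-{[3-(tert-butoxy)-3-oxopropanoyl]oxy}-6-[(2-pentyl-1,3-dioxolan-2-yl)methyl]benzoate F4. Insertion of the aryne from 20 (CsF, MeCN, as in step 12) should give benzyl 2-(benzyloxy)-4-({2,4-bis(benzyloxy)-6-[2-(tert-butoxy)-2-oxoethyl]benzoyl}oxy)-6-[(2-pentyl-1,3-dioxolan-2-yl)methyl]benzoate F5. TFA in wet CH2Cl2 should remove the tert-butyl group and the dioxolane together to give {3,5-bis(benzyloxy)-2-[(3-(benzyloxy)-4-[(benzyloxy)carbonyl]-5-(2-oxoheptyl)phenoxy)carbonyl]phenyl}acetic acid F6. Thioesterification (EtSH, DCC, DMAP) should give the S-ethyl thioester of that acid, benzyl 2-(benzyloxy)-4-({2,4-bis(benzyloxy)-6-[2-(ethylsulfanyl)-2-oxoethyl]benzoyl}oxy)-6-(2-oxoheptyl)benzoate F7. Fukuyama coupling of F7 with commercial pentylzinc bromide (PdCl2(PPh3)2, THF/toluene, rt) comes back to the route at 26.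

3. Step 5. The benzylic anion 8 may take a proton from the α-CH2 of amide 3 and revert to 7, it may condense with the ester of unreacted 7, or the keto ester may lactonize to the isocoumarin during the quench. The fallback makes the same C–C bond at the alcohol oxidation level and accepts the lactone. It sets out from 7: anion 8 is trapped with hexanal at −78 °C, and on warming the alkoxide should close onto the benzyl ester to give racemic 8-(benzyloxy)-3-pentyl-6-(prop-2-en-1-yloxy)-3,4-dihydro-1H-isochromen-1-one F8. KOH in aqueous EtOH should open the lactone to racemic potassium 2-(benzyloxy)-6-(2-hydroxyheptyl)-4-(prop-2-en-1-yloxy)benzoate F9. After evaporation, BnBr in DMF should give racemic benzyl 2-(benzyloxy)-6-(2-hydroxyheptyl)-4-(prop-2-en-1-yloxy)benzoate F10. Prompt Dess–Martin oxidation of F10 removes the stereocentre and comes back to the route at 10.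

**Further compounds**
F1 | step 12 | benzyl 2,4-bis(benzyloxy)-6-[(2-pentyl-1,3-dioxolan-2-yl)methyl]benzoate | CCCCCC1(Cc2cc(OCc3ccccc3)cc(OCc3ccccc3)c2C(=O)OCc2ccccc2)OCCO1
F2 | step 12 | 2,4-bis(benzyloxy)-6-[(2-pentyl-1,3-dioxolan-2-yl)methyl]benzoic acid | CCCCCC1(Cc2cc(OCc3ccccc3)cc(OCc3ccccc3)c2C(O)=O)OCCO1
F3 | step 12 | benzyl 2-(benzyloxy)-4-({2,4-bis(benzyloxy)-6-[(2-pentyl-1,3-dioxolan-2-yl)methyl]benzoyl}oxy)-6-[(2-pentyl-1,3-dioxolan-2-yl)methyl]benzoate | CCCCCC1(Cc2cc(OCc3ccccc3)cc(OCc3ccccc3)c2C(=O)Oc2cc(CC3(CCCCC)OCCO3)c(C(=O)OCc3ccccc3)c(OCc3ccccc3)c2)OCCO1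
F4 | step 13 | benzyl 2-(benzyloxy)-4-{[3-(tert-butoxy)-3-oxopropanoyl]oxy}-6-[(2-pentyl-1,3-dioxolan-2-yl)methyl]benzoate | CCCCCC1(Cc2cc(OC(=O)CC(=O)OC(C)(C)C)cc(OCc3ccccc3)c2C(=O)OCc2ccccc2)OCCO1
F5 | step 13 | benzyl 2-(benzyloxy)-4-({2,4-bis(benzyloxy)-6-[2-(tert-butoxy)-2-oxoethyl]benzoyl}oxy)-6-[(2-pentyl-1,3-dioxolan-2-yl)methyl]benzoate | CCCCCC1(Cc2cc(OC(=O)c3c(OCc4ccccc4)cc(OCc4ccccc4)cc3CC(=O)OC(C)(C)C)cc(OCc3ccccc3)c2C(=O)OCc2ccccc2)OCCO1
F6 | step 13 | {3,5-bis(benzyloxy)-2-[(3-(benzyloxy)-4-[(benzyloxy)carbonyl]-5-(2-oxoheptyl)phenoxy)carbonyl]phenyl}acetic acid | CCCCCC(=O)Cc1cc(OC(=O)c2c(OCc3ccccc3)cc(OCc3ccccc3)cc2CC(=O)O)cc(OCc2ccccc2)c1C(=O)OCc1ccccc1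
F7 | step 13 | benzyl 2-(benzyloxy)-4-({2,4-bis(benzyloxy)-6-[2-(ethylsulfanyl)-2-oxoethyl]benzoyl}oxy)-6-(2-oxoheptyl)benzoate | CCCCCC(=O)Cc1cc(OC(=O)c2c(OCc3ccccc3)cc(OCc3ccccc3)cc2CC(=O)SCC)cc(OCc2ccccc2)c1C(=O)OCc1ccccc1
F8 | step 5 | racemic 8-(benzyloxy)-3-pentyl-6-(prop-2-en-1-yloxy)-3,4-dihydro-1H-isochromen-1-one | CCCCCC1Cc2cc(OCC=C)cc(OCc3ccccc3)c2C(=O)O1
F9 | step 5 | racemic potassium 2-(benzyloxy)-6-(2-hydroxyheptyl)-4-(prop-2-en-1-yloxy)benzoate | CCCCCC(O)Cc1cc(OCC=C)cc(OCc2ccccc2)c1C(=O)[O-].[K+]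
F10 | step 5 | racemic benzyl 2-(benzyloxy)-6-(2-hydroxyheptyl)-4-(prop-2-en-1-yloxy)benzoate | CCCCCC(O)Cc1cc(OCC=C)cc(OCc2ccccc2)c1C(=O)OCc1ccccc1
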